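A direct plan would formylate 1,3-bis(benzyloxy)-5-bromobenzene A1 with POCl3/DMF to 2,4-bis(benzyloxy)-6-bromobenzaldehyde A2.
A lithium aldol addition of 2-(benzyloxy)-1-[3-(benzyloxy)-4-methoxyphenyl]ethan-1-one A3 to A2, then Dess–Martin oxidation, would give the bromo 1,3-diketone A4.
A CuI-catalysed Ullmann O-arylation of A4 would close ring C at O1–C8a to the tetrabenzyl flavonol A5; hydrogenolysis of A5 would give tamarixetin A6, which DCC/Bu4N·HSO4 would sulfate at 3-OH and 7-OH before exchange to the acid form.
- Weak, the formylation of A1: it would have to take the CH next to bromine and not the CH between the two benzyloxy groups, so an isomer question would open an eleven-step sequence.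
- Weak, the aldol/oxidation pair from A3 and A2 to A4: it would make an alcohol and two stereocentres only to erase them, and the four benzyl ethers of A5 would go on and off around a ring A that is plain phloroglucinol in the target.
- Weak, the disulfation of unprotected A6: it would rest on reagent selectivity between the sluggish 3-OH and the free 3'-OH, at the last stage and on the most valuable material.

**Retrosynthetic overview of the new route**
- Ring C would be cut at C4–C4a and O1–C2. Ring A (C4a, C5, C6, C7, C8, C8a, with oxygen at C5, C7 and C8a) is unprotected phloroglucinol; its three CH carbons are equivalent, so any of them can become C4a without halogen, formyl or protecting group.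
- The partner would be an α-silyloxy aroylacetate carrying C2, C3, C4, the C3 oxygen and ring B. One thermal operation (Mentzer type, through an aroylketene) would acylate phloroglucinol at carbon and close the pyranone; rings A and B are bought, ring C forms last, and 5-OH and 7-OH are free from the outset.
- C2–C3 would be made beforehand by C-acylation of a silyl glycolate enolate with O-benzylisovanilloyl chloride, so no regiochemical formylation and no aldol/oxidation detour arise.
- After desilylation only 3'-O stays blocked (benzyl), so the disulfation meets just 3-OH, 7-OH and the chelated 5-OH; the benzyl ether would be removed last by hydrogenolysis, which aryl sulfate salts tolerate.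

Key step: step 3

Remark: the target is drawn as the free bis(hydrogen sulfate) and is taken as that acid form, to be handled cold and isolated by lyophilisation.

Step 1
Reactants: 1 isovanillic acid (3-hydroxy-4-methoxybenzoic acid); 2 benzyl bromide
Product: 4 3-(benzyloxy)-4-methoxybenzoic acid, via benzyl ester 3 (not isolated)
Conditions: BnBr (2.3 equiv), K2CO3, DMF, 60 °C; then NaOH, MeOH/H2O, 60 °C; HCl to pH 2
Reagents that add atoms: benzyl bromide (compound 2), BrCc1ccccc1; sodium hydroxide, [Na+].[OH-]
Why: Williamson alkylation of the phenoxide and the carboxylate gives the benzyl ether benzyl ester, and saponification then cleaves only the ester, so one pot should deliver the O-benzyl acid.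

Step 2
Reactants: 4 3-(benzyloxy)-4-methoxybenzoic acid; 5 ethyl 2-[(tert-butyldimethylsilyl)oxy]acetate
Product: 8 ethyl 3-[3-(benzyloxy)-4-methoxyphenyl]-2-[(tert-butyldimethylsilyl)oxy]-3-oxopropanoate (racemic), via acid chloride 6 (not isolated), via lithium ester enolate 7 (not isolated)
Conditions: 4, (COCl)2 (1.3 equiv), DMF (cat.), CH2Cl2, rt, evaporation; 5 (2.2 equiv), LiN(iPr)2 (2.2 equiv), THF, −78 °C; then 6 in THF, −78 °C; AcOH quench at −78 °C
Reagents that add atoms: none
Why: Acid chloride formation followed by crossed Claisen-type C-acylation of a preformed lithium ester enolate; the second equivalent of enolate deprotonates the β-keto ester as it forms and so shields it from a second acylation, and the new stereocentre at C2 is formed racemic and disappears in step 3.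

Step 3
Reactants: 8 ethyl 3-[3-(benzyloxy)-4-methoxyphenyl]-2-[(tert-butyldimethylsilyl)oxy]-3-oxopropanoate; 9 phloroglucinol (benzene-1,3,5-triol, anhydrous)
Product: 13 2-[3-(benzyloxy)-4-methoxyphenyl]-3,5,7-trihydroxy-4H-chromen-4-one (3'-O-benzyltamarixetin), via aroylketene 10 (not isolated), via aryl 1,3-diketone 11 (not isolated), via 3-O-silyl flavonol 12 (not isolated)
Conditions: 9 (2 equiv), neat melt, 240 °C, argon, 10–20 min (microwave or metal bath), EtOH and H2O distilled off; then Et3N·3HF, THF, rt
Reagents that add atoms: none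
Why: Thermal loss of ethanol from the enol form of 8 should give aroylketene 10, whose ketene carbon (the future C4) acylates a ring CH of phloroglucinol (directly or through a reversible aryl ester that regenerates 10) to give the 2-hydroxyaryl 1,3-diketone 11, and cyclodehydration then forms O1–C2; this is the Mentzer pyrone synthesis, the thermal condensation of phloroglucinol with aroylacetates to 5,7-dihydroxyflavones, which also accepts α-alkoxy aroylacetates. Ring C closes by 6-exo-trig attack of an ortho hydroxyl of 11 on the aryl ketone carbon followed by loss of water, and the aromatic 4-pyranone with its chelated 5-OH drives the sequence. No stereocentre is formed, and the racemic centre of 8 becomes sp2 C3. The step needs flavone over 4-arylcoumarin (Pechmann) closure, C- over O-acylation and monoannulation: without acid the ketene carbon is the only strong electrophile while the aryl ketone is deactivated by the para methoxy group, O-acylation is reversible at this temperature whereas C-acylation is not, and the first acyl group deactivates ring A. No site selectivity on ring A is needed, because the three CH carbons of phloroglucinol are equivalent and either ortho hydroxyl gives the same product. Silyl transfer among the hydroxyl groups in the melt is harmless, because Et3N·3HF converges every silylated form on 13 and leaves the 3'-O-benzyl ether as the only protected oxygen.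

Step 4
Reactants: 13 2-[3-(benzyloxy)-4-methoxyphenyl]-3,5,7-trihydroxy-4H-chromen-4-one
Product: 15 disodium 2-[3-(benzyloxy)-4-methoxyphenyl]-5-hydroxy-4-oxo-4H-chromene-3,7-diyl disulfate, via bis(pyridinium) disulfate 14 (not isolated)
Conditions: SO3·pyridine (6 equiv), pyridine, rt → 45 °C, followed by HPLC; then aq NaHCO3, evaporation of all pyridine; C18 or Sephadex LH-20 (H2O/MeOH)
Reagents that add atoms: sulfur trioxide pyridine complex, O=S(=O)([O-])[n+]1ccccc1; sodium hydrogen carbonate, [Na+].OC(=O)[O-]
Why: Sulfation by SO3 transfer from the pyridine complex to the phenolic 7-OH and the enolic 3-OH; 3'-O is blocked as its benzyl ether and 5-OH is held in a six-membered hydrogen bond to C4=O, the least reactive hydroxyl of a flavonol, so an excess of reagent can drive the sluggish 3-OH without a selectivity problem.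

Step 5
Reactants: 15 disodium 2-[3-(benzyloxy)-4-methoxyphenyl]-5-hydroxy-4-oxo-4H-chromene-3,7-diyl disulfate
Product: 17 CNP0574123.0, via the target's disodium salt 16 (not isolated)
Conditions: H2 (1 atm), 10% Pd/C, MeOH/H2O 1:1, rt; filtration; Dowex 50W-X8 (H+ form), H2O, 0–5 °C; immediate lyophilisation
Reagents that add atoms: none
Why: Catalytic hydrogenolysis of the single aryl benzyl ether, which should spare aryl sulfate salts, the methyl ether and the aromatic 4-pyranone, followed by cation exchange that replaces sodium by protons without any bond change; the pyridine-free salt avoids catalyst inhibition, and cold, brief handling limits acid-catalysed hydrolysis of the sulfate half esters.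

**Compound list**

1 | isovanillic acid (3-hydroxy-4-methoxybenzoic acid) | COc1ccc(C(=O)O)cc1O | starting material
2 | benzyl bromide | BrCc1ccccc1 | starting material
3 | benzyl 3-(benzyloxy)-4-methoxybenzoate | COc1ccc(C(=O)OCc2ccccc2)cc1OCc1ccccc1 | intermediate (not isolated)
4 | 3-(benzyloxy)-4-methoxybenzoic acid | COc1ccc(C(=O)O)cc1OCc1ccccc1 | intermediate
5 | ethyl 2-[(tert-butyldimethylsilyl)oxy]acetate | CCOC(=O)CO[Si](C)(C)C(C)(C)C | starting material
6 | 3-(benzyloxy)-4-methoxybenzoyl chloride | COc1ccc(C(=O)Cl)cc1OCc1ccccc1 | intermediate (not isolated)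
7 | lithium 2-[(tert-butyldimethylsilyl)oxy]-1-ethoxyethen-1-olate (lithium enolate of 5, geometry immaterial) | CCOC(O[Li])=CO[Si](C)(C)C(C)(C)C | intermediate (not isolated)
8 | ethyl 3-[3-(benzyloxy)-4-methoxyphenyl]-2-[(tert-butyldimethylsilyl)oxy]-3-oxopropanoate (racemic) | CCOC(=O)C(O[Si](C)(C)C(C)(C)C)C(=O)c1ccc(OC)c(OCc2ccccc2)c1 | intermediate
9 | phloroglucinol (benzene-1,3,5-triol) | Oc1cc(O)cc(O)c1 | starting material
10 | 3-[3-(benzyloxy)-4-methoxyphenyl]-2-[(tert-butyldimethylsilyl)oxy]-3-oxoprop-1-en-1-one (aroylketene) | O=C=C(O[Si](C)(C)C(C)(C)C)C(=O)c1ccc(OC)c(OCc2ccccc2)c1 | intermediate (not isolated)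
11 | 1-[3-(benzyloxy)-4-methoxyphenyl]-2-[(tert-butyldimethylsilyl)oxy]-3-(2,4,6-trihydroxyphenyl)propane-1,3-dione (racemic, enolisable) | COc1ccc(C(=O)C(O[Si](C)(C)C(C)(C)C)C(=O)c2c(O)cc(O)cc2O)cc1OCc1ccccc1 | intermediate (not isolated)
12 | 2-[3-(benzyloxy)-4-methoxyphenyl]-3-[(tert-butyldimethylsilyl)oxy]-5,7-dihydroxy-4H-chromen-4-one | COc1ccc(-c2oc3cc(O)cc(O)c3c(=O)c2O[Si](C)(C)C(C)(C)C)cc1OCc1ccccc1 | intermediate (not isolated)
13 | 2-[3-(benzyloxy)-4-methoxyphenyl]-3,5,7-trihydroxy-4H-chromen-4-one (3'-O-benzyltamarixetin) | COc1ccc(-c2oc3cc(O)cc(O)c3c(=O)c2O)cc1OCc1ccccc1 | intermediate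
14 | bis(pyridinium) 2-[3-(benzyloxy)-4-methoxyphenyl]-5-hydroxy-4-oxo-4H-chromene-3,7-diyl disulfate | COc1ccc(-c2oc3cc(OS(=O)(=O)[O-])cc(O)c3c(=O)c2OS(=O)(=O)[O-])cc1OCc1ccccc1.c1cc[nH+]cc1.c1cc[nH+]cc1 | intermediate (not isolated)
15 | disodium 2-[3-(benzyloxy)-4-methoxyphenyl]-5-hydroxy-4-oxo-4H-chromene-3,7-diyl disulfate | COc1ccc(-c2oc3cc(OS(=O)(=O)[O-])cc(O)c3c(=O)c2OS(=O)(=O)[O-])cc1OCc1ccccc1.[Na+].[Na+] | intermediate
16 | disodium salt of the target | COc1ccc(-c2oc3cc(OS(=O)(=O)[O-])cc(O)c3c(=O)c2OS(=O)(=O)[O-])cc1O.[Na+].[Na+] | intermediate (not isolated)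
17 | 5-hydroxy-2-(3-hydroxy-4-methoxyphenyl)-4-oxo-4H-chromene-3,7-diyl bis(hydrogen sulfate) | COc1ccc(-c2oc3cc(OS(=O)(=O)O)cc(O)c3c(=O)c2OS(=O)(=O)O)cc1O | target

Total step count: 5. Longest linear sequence: 5 steps (1 → 4 → 8 → 13 → 15 → 17).

**Steps most likely to fail**

Step 3. The melt may fail through silyl loss from 8 before annulation, decomposition of the α-oxygenated aroylketene, or Pechmann-type closure to the 4-arylcoumarin. The fallback builds ring C stepwise by the Allan–Robinson flavonol synthesis and sets out from 9 and 6. Houben–Hoesch acylation of phloroglucinol 9 with cyanomethyl benzoate (ZnCl2, HCl, Et2O, 0 °C; then hot water) would give 2-oxo-2-(2,4,6-trihydroxyphenyl)ethyl benzoate F1. Acid chloride 6 and the sodium salt of acid 4 would give 3-(benzyloxy)-4-methoxybenzoic anhydride F2. Fusion of F1 with F2 and the potassium salt of 4 at 170–180 °C would give the O-acylated flavonol, chiefly 3-(benzoyloxy)-2-[3-(benzyloxy)-4-methoxyphenyl]-5-hydroxy-4-oxo-4H-chromen-7-yl 3-(benzyloxy)-4-methoxybenzoate F3. KOH in aqueous ethanol would cleave the esters, and the route is rejoined at 13.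

Step 4. Sulfation may stall at the hindered enolic 3-OH, creep onto 5-OH under forcing, or give salts that cannot be freed from inorganic sulfate. The fallback uses protected sulfate diesters and sets out from 13. 2,2,2-Trichloroethyl chlorosulfate, Et3N and DMAP in THF would give the neutral, silica-stable 2-[3-(benzyloxy)-4-methoxyphenyl]-5-hydroxy-4-oxo-4H-chromene-3,7-diyl bis(2,2,2-trichloroethyl) bis(sulfate) F4. Transfer hydrogenolysis (10% Pd/C, HCO2NH4, MeOH) should remove both trichloroethyl groups and the aryl benzyl ether to give the target's diammonium salt F5. The H+ resin treatment of step 5 would convert F5 into 17, where the route is rejoined.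

Step 2. The enolate acylation may go astray through O-acylation, double acylation, or O-to-O silyl migration in the product enolate. The fallback installs the C3 oxygen after the carbon skeleton and sets out from 4. Carbonyldiimidazole, then Mg(O2CCH2CO2Et)2 in THF (Masamune–Brooks homologation) would give ethyl 3-[3-(benzyloxy)-4-methoxyphenyl]-3-oxopropanoate F6. Dimethyldioxirane in acetone would hydroxylate its enol to ethyl 3-[3-(benzyloxy)-4-methoxyphenyl]-2-hydroxy-3-oxopropanoate F7. TBSCl and imidazole in DMF would silylate the hydroxyl, and the route is rejoined at 8.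

**Further compounds**

F1 | step 3 | 2-oxo-2-(2,4,6-trihydroxyphenyl)ethyl benzoate | O=C(COC(=O)c1ccccc1)c1c(O)cc(O)cc1O
F2 | step 3 | 3-(benzyloxy)-4-methoxybenzoic anhydride | COc1ccc(C(=O)OC(=O)c2ccc(OC)c(OCc3ccccc3)c2)cc1OCc1ccccc1
F3 | step 3 | 3-(benzoyloxy)-2-[3-(benzyloxy)-4-methoxyphenyl]-5-hydroxy-4-oxo-4H-chromen-7-yl 3-(benzyloxy)-4-methoxybenzoate | COc1ccc(-c2oc3cc(OC(=O)c4ccc(OC)c(OCc5ccccc5)c4)cc(O)c3c(=O)c2OC(=O)c2ccccc2)cc1OCc1ccccc1
F4 | step 4 | 2-[3-(benzyloxy)-4-methoxyphenyl]-5-hydroxy-4-oxo-4H-chromene-3,7-diyl bis(2,2,2-trichloroethyl) bis(sulfate) | COc1ccc(-c2oc3cc(OS(=O)(=O)OCC(Cl)(Cl)Cl)cc(O)c3c(=O)c2OS(=O)(=O)OCC(Cl)(Cl)Cl)cc1OCc1ccccc1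
F5 | step 4 | diammonium salt of the target | COc1ccc(-c2oc3cc(OS(=O)(=O)[O-])cc(O)c3c(=O)c2OS(=O)(=O)[O-])cc1O.[NH4+].[NH4+]
F6 | step 2 | ethyl 3-[3-(benzyloxy)-4-methoxyphenyl]-3-oxopropanoate | CCOC(=O)CC(=O)c1ccc(OC)c(OCc2ccccc2)c1
F7 | step 2 | ethyl 3-[3-(benzyloxy)-4-methoxyphenyl]-2-hydroxy-3-oxopropanoate (racemic) | CCOC(=O)C(O)C(=O)c1ccc(OC)c(OCc2ccccc2)c1
A1 | direct plan | 1,3-bis(benzyloxy)-5-bromobenzene | Brc1cc(OCc2ccccc2)cc(OCc2ccccc2)c1
A2 | direct plan | 2,4-bis(benzyloxy)-6-bromobenzaldehyde | O=Cc1c(Br)cc(OCc2ccccc2)cc1OCc1ccccc1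
A3 | direct plan | 2-(benzyloxy)-1-[3-(benzyloxy)-4-methoxyphenyl]ethan-1-one | COc1ccc(C(=O)COCc2ccccc2)cc1OCc1ccccc1
A4 | direct plan | 2-(benzyloxy)-1-[2,4-bis(benzyloxy)-6-bromophenyl]-3-[3-(benzyloxy)-4-methoxyphenyl]propane-1,3-dione (racemic) | COc1ccc(C(=O)C(OCc2ccccc2)C(=O)c2c(Br)cc(OCc3ccccc3)cc2OCc2ccccc2)cc1OCc1ccccc1
A5 | direct plan | 3,5,7-tris(benzyloxy)-2-[3-(benzyloxy)-4-methoxyphenyl]-4H-chromen-4-one | COc1ccc(-c2oc3cc(OCc4ccccc4)cc(OCc4ccccc4)c3c(=O)c2OCc2ccccc2)cc1OCc1ccccc1
A6 | direct plan | tamarixetin (3,5,7-trihydroxy-2-(3-hydroxy-4-methoxyphenyl)-4H-chromen-4-one) | COc1ccc(-c2oc3cc(O)cc(O)c3c(=O)c2O)cc1O
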